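**Retrosynthetic overview**
- Target 16 comes from a 7,4'-bis-O-silyl quercetin by sulfation of the 3-OH and 3'-OH only; these two oxygens are carried as benzyl ethers from the ring-forming step onward, and the chelated 5-OH is never protected.
- Ring C (the 4-pyranone, the only ring made) is cut at C4–C4a and O1–C2, giving phloroglucinol and an ethyl 2-benzyloxy-3-aryl-3-oxopropanoate.
- The strategy rests on ring A: its oxygens O1, O5 and O7 sit on alternate carbons (C8a, C5, C7), so the three CH carbons are equivalent and any one can become C4a. C2, C3 (with O3 attached) and C4 therefore arrive as one three-carbon unit with no regiochemical question.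
- The ketoester comes from Claisen acylation of ethyl benzyloxyacetate with 3-benzyloxy-4-silyloxybenzoyl chloride; the 3-O-benzyl/4-OH pattern comes from dianion mono-benzylation of ethyl protocatechuate.
- Order of rings: A and B are bought, ring C is closed in step 6.

Key step: step 6

Remark (assumption): the target has no stereogenic element, so no stereocontrol is needed. Sulfated compounds 15 and 16 are written as neutral hydrogen sulfates, although they would be handled as pyridinium or tetrabutylammonium salts until the final cation exchange. The α-carbon of 7, 8 and 11 is a racemic, enolisable centre that becomes sp2 C3 in step 6.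

**Step 1**
Reactants: 1 ethyl 3,4-dihydroxybenzoate
Product: 2 ethyl 3-(benzyloxy)-4-hydroxybenzoate
Conditions: NaH (2.1 equiv), DMF, 0 °C; BnBr (1.0 equiv), 0 °C to rt; 1 M HCl
Reagents that add atoms: benzyl bromide, BrCc1ccccc1
Why: Regioselective Williamson mono-O-alkylation of a catechol dianion; the O4 phenoxide is delocalised into the para ester, so the O3 phenoxide is the stronger nucleophile and should take the single equivalent of benzyl bromide.

**Step 2**
Reactants: 2 ethyl 3-(benzyloxy)-4-hydroxybenzoate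
Product: 3 3-(benzyloxy)-4-hydroxybenzoic acid
Conditions: NaOH (3 equiv), EtOH–H2O, 70 °C; 1 M HCl
Reagents that add atoms: sodium hydroxide, [Na+].[OH-]
Why: Ester saponification; the benzyl ether is inert to hydroxide and acidification should return the free hydroxy acid.

**Step 3**
Reactants: 3 3-(benzyloxy)-4-hydroxybenzoic acid
Product: 4 tert-butyldimethylsilyl 3-(benzyloxy)-4-[(tert-butyldimethylsilyl)oxy]benzoate
Conditions: TBSCl (2.3 equiv), imidazole (5 equiv), DMF, rt; hexane extraction
Reagents that add atoms: tert-butyldimethylsilyl chloride, CC(C)(C)[Si](C)(C)Cl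
Why: Imidazole-mediated silylation of both acidic OH groups; the phenol is masked for the enolate chemistry and the silyl ester serves as a neutral precursor of the acid chloride.

**Step 4**
Reactants: 4 tert-butyldimethylsilyl 3-(benzyloxy)-4-[(tert-butyldimethylsilyl)oxy]benzoate; 5 ethyl benzyloxyacetate
Product: 7 ethyl 2-(benzyloxy)-3-{3-(benzyloxy)-4-[(tert-butyldimethylsilyl)oxy]phenyl}-3-oxopropanoate (racemic), via acid chloride 6 (not isolated)
Conditions: (COCl)2 (1.2 equiv), DMF (cat.), CH2Cl2, 0 °C to rt, evaporate; 5 (2.1 equiv), LiHMDS (2.0 equiv), THF, −78 °C, then 6, −78 to −40 °C; 1 M HCl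
Reagents that add atoms: oxalyl chloride, O=C(Cl)C(=O)Cl (supplies the chlorine of 6 only; none of its atoms remain in 7)
Why: The silyl ester should be converted into the acid chloride by the Vilsmeier reagent without acid and without loss of the aryl silyl ether, and Claisen C-acylation of the chelated lithium enolate of the α-alkoxy ester then gives the β-ketoester; two equivalents of enolate are used because the product is deprotonated as it forms.

**Step 5**
Reactants: 7 ethyl 2-(benzyloxy)-3-{3-(benzyloxy)-4-[(tert-butyldimethylsilyl)oxy]phenyl}-3-oxopropanoate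
Product: 8 ethyl 2-(benzyloxy)-3-[3-(benzyloxy)-4-hydroxyphenyl]-3-oxopropanoate (racemic)
Conditions: TBAF (1.1 equiv), AcOH (1.2 equiv), THF, 0 °C
Reagents that add atoms: none
Why: Fluoride cleavage of an aryl silyl ether, buffered with acetic acid so that the β-ketoester does not suffer retro-Claisen cleavage.

**Step 6**
Reactants: 8 ethyl 2-(benzyloxy)-3-[3-(benzyloxy)-4-hydroxyphenyl]-3-oxopropanoate; 9 phloroglucinol (anhydrous)
Product: 12 3-(benzyloxy)-2-[3-(benzyloxy)-4-hydroxyphenyl]-5,7-dihydroxy-4H-chromen-4-one, via acylketene 10 (not isolated), via aryl diketone 11 (not isolated)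
Conditions: 9 (3 equiv, dried), neat melt, 240 °C, Ar stream, 20 min (metal bath or microwave)
Reagents that add atoms: none
Why: On heating, 8 should lose ethanol to give acylketene 10, which C-acylates molten phloroglucinol at one of its three equivalent ring CH positions (C4–C4a, diketone 11); the flanking phenol then adds to the aryl ketone carbon in a 6-exo-trig closure (O1–C2) and the hemiketal dehydrates to the 4-pyranone, so ring C forms with O3 already in place. The closest known reaction type is the thermal Mentzer chromone synthesis of 5,7-dihydroxyflavones from phloroglucinol and aroylacetates, α-substituted ketoesters included. No stereocentre is formed, and the racemic α-carbon of 8 becomes the sp2 C3. The step needs chromone over 4-arylcoumarin and ring C-acylation over lasting O-acylation: the acid-free melt gives no Pechmann activation of the ketone, the α-benzyloxy group further hinders arene attack at the ketone carbon, and aryl β-ketoesters formed by O-acylation (on phloroglucinol or on the weakly nucleophilic, para-acylated 4-OH of ring B) should revert to 10 at this temperature until the irreversible cyclodehydration drains them. Excess dry phloroglucinol and a gas stream that carries off ethanol and water should suppress hydrolysis and decarboxylation of the ketoester.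

**Step 7**
Reactants: 12 3-(benzyloxy)-2-[3-(benzyloxy)-4-hydroxyphenyl]-5,7-dihydroxy-4H-chromen-4-one
Product: 13 3-(benzyloxy)-2-{3-(benzyloxy)-4-[(triisopropylsilyl)oxy]phenyl}-5-hydroxy-7-[(triisopropylsilyl)oxy]-4H-chromen-4-one
Conditions: TIPSCl (2.3 equiv), imidazole (5 equiv), DMF, 0 °C to rt
Reagents that add atoms: triisopropylsilyl chloride, CC(C)[Si](Cl)(C(C)C)C(C)C
Why: Phenol silylation at the two acidic, unchelated hydroxyls (O7 and O4'), while the 5-OH stays locked in its hydrogen bond to the C4 carbonyl; the bulky triisopropylsilyl group is chosen because it resists O4'→O3' migration and solvolysis at O7 in the next steps.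

**Step 8**
Reactants: 13 3-(benzyloxy)-2-{3-(benzyloxy)-4-[(triisopropylsilyl)oxy]phenyl}-5-hydroxy-7-[(triisopropylsilyl)oxy]-4H-chromen-4-one
Product: 14 3,5-dihydroxy-2-{3-hydroxy-4-[(triisopropylsilyl)oxy]phenyl}-7-[(triisopropylsilyl)oxy]-4H-chromen-4-one
Conditions: H2 (1 atm), 10% Pd/C, EtOAc–THF, rt
Reagents that add atoms: none
Why: Catalytic hydrogenolysis of both benzyl ethers under neutral, aprotic conditions; the silyl ethers and the tetrasubstituted, vinylogous-ester C2=C3 bond should not react.

**Step 9**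
Reactants: 14 3,5-dihydroxy-2-{3-hydroxy-4-[(triisopropylsilyl)oxy]phenyl}-7-[(triisopropylsilyl)oxy]-4H-chromen-4-one
Product: 15 5-hydroxy-4-oxo-2-{3-(sulfooxy)-4-[(triisopropylsilyl)oxy]phenyl}-7-[(triisopropylsilyl)oxy]-4H-chromen-3-yl hydrogen sulfate (handled as the bis-pyridinium salt)
Conditions: SO3·pyridine (6 equiv), pyridine, rt; MeOH quench, evaporate, used crude
Reagents that add atoms: sulfur trioxide–pyridine complex, O=S(=O)([O-])[n+]1ccccc1
Why: O-Sulfation with an amine–sulfur trioxide complex should take the 3-OH and 3'-OH and leave the strongly chelated 5-OH, the least reactive hydroxyl of the flavonol; pyridine is too weak a base to form the phenoxide that would trigger silyl migration.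

**Step 10**
Reactants: 15 5-hydroxy-4-oxo-2-{3-(sulfooxy)-4-[(triisopropylsilyl)oxy]phenyl}-7-[(triisopropylsilyl)oxy]-4H-chromen-3-yl hydrogen sulfate
Product: 16 quercetin 3,3'-bissulfate, 2-[4-hydroxy-3-(sulfooxy)phenyl]-5,7-dihydroxy-4-oxo-4H-chromen-3-yl hydrogen sulfate
Conditions: TBAF (2.5 equiv), AcOH (2.5 equiv), THF, 0 °C; C18 (H2O–MeCN); Dowex 50WX8 (H+), H2O, 0 °C; lyophilise
Reagents that add atoms: none
Why: Buffered fluoride cleaves the two aryl silyl ethers while sulfate monoester anions are inert to fluoride; a short, cold cation exchange then gives the hydrogen sulfate form, which should be stored cold or as a salt.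

**Compound list**
1 | ethyl 3,4-dihydroxybenzoate | CCOC(=O)c1ccc(O)c(O)c1 | starting material
2 | ethyl 3-(benzyloxy)-4-hydroxybenzoate | CCOC(=O)c1ccc(O)c(OCc2ccccc2)c1 | intermediate
3 | 3-(benzyloxy)-4-hydroxybenzoic acid | O=C(O)c1ccc(O)c(OCc2ccccc2)c1 | intermediate
4 | tert-butyldimethylsilyl 3-(benzyloxy)-4-[(tert-butyldimethylsilyl)oxy]benzoate | CC(C)(C)[Si](C)(C)OC(=O)c1ccc(O[Si](C)(C)C(C)(C)C)c(OCc2ccccc2)c1 | intermediate
5 | ethyl benzyloxyacetate | CCOC(=O)COCc1ccccc1 | starting material
6 | 3-(benzyloxy)-4-[(tert-butyldimethylsilyl)oxy]benzoyl chloride (not isolated) | O=C(Cl)c1ccc(O[Si](C)(C)C(C)(C)C)c(OCc2ccccc2)c1 | intermediate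
7 | ethyl 2-(benzyloxy)-3-{3-(benzyloxy)-4-[(tert-butyldimethylsilyl)oxy]phenyl}-3-oxopropanoate (racemic) | CCOC(=O)C(OCc1ccccc1)C(=O)c1ccc(O[Si](C)(C)C(C)(C)C)c(OCc2ccccc2)c1 | intermediate
8 | ethyl 2-(benzyloxy)-3-[3-(benzyloxy)-4-hydroxyphenyl]-3-oxopropanoate (racemic) | CCOC(=O)C(OCc1ccccc1)C(=O)c1ccc(O)c(OCc2ccccc2)c1 | intermediate
9 | phloroglucinol (benzene-1,3,5-triol, anhydrous) | Oc1cc(O)cc(O)c1 | starting material
10 | 2-(benzyloxy)-1-[3-(benzyloxy)-4-hydroxyphenyl]prop-2-ene-1,3-dione (acylketene, not isolated) | O=C=C(OCc1ccccc1)C(=O)c1ccc(O)c(OCc2ccccc2)c1 | intermediate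
11 | 2-(benzyloxy)-1-[3-(benzyloxy)-4-hydroxyphenyl]-3-(2,4,6-trihydroxyphenyl)propane-1,3-dione (racemic, not isolated) | O=C(c1ccc(O)c(OCc2ccccc2)c1)C(OCc1ccccc1)C(=O)c1c(O)cc(O)cc1O | intermediate
12 | 3-(benzyloxy)-2-[3-(benzyloxy)-4-hydroxyphenyl]-5,7-dihydroxy-4H-chromen-4-one | O=c1c(OCc2ccccc2)c(-c2ccc(O)c(OCc3ccccc3)c2)oc2cc(O)cc(O)c12 | intermediate
13 | 3-(benzyloxy)-2-{3-(benzyloxy)-4-[(triisopropylsilyl)oxy]phenyl}-5-hydroxy-7-[(triisopropylsilyl)oxy]-4H-chromen-4-one | O=c1c(OCc2ccccc2)c(-c2ccc(O[Si](C(C)C)(C(C)C)C(C)C)c(OCc3ccccc3)c2)oc2cc(O[Si](C(C)C)(C(C)C)C(C)C)cc(O)c12 | intermediate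
14 | 3,5-dihydroxy-2-{3-hydroxy-4-[(triisopropylsilyl)oxy]phenyl}-7-[(triisopropylsilyl)oxy]-4H-chromen-4-one | O=c1c(O)c(-c2ccc(O[Si](C(C)C)(C(C)C)C(C)C)c(O)c2)oc2cc(O[Si](C(C)C)(C(C)C)C(C)C)cc(O)c12 | intermediate
15 | 5-hydroxy-4-oxo-2-{3-(sulfooxy)-4-[(triisopropylsilyl)oxy]phenyl}-7-[(triisopropylsilyl)oxy]-4H-chromen-3-yl hydrogen sulfate | O=c1c(OS(=O)(=O)O)c(-c2ccc(O[Si](C(C)C)(C(C)C)C(C)C)c(OS(=O)(=O)O)c2)oc2cc(O[Si](C(C)C)(C(C)C)C(C)C)cc(O)c12 | intermediate
16 | quercetin 3,3'-bissulfate | O=c1c(OS(=O)(=O)O)c(-c2ccc(O)c(OS(=O)(=O)O)c2)oc2cc(O)cc(O)c12 | target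

**Totals**
Total step count: 10. Longest linear sequence: 10 steps (1 to 16); compounds 5 and 9 enter as bought materials.

**Steps most likely to fail**

Step 6. The melt may consume the ketoester by hydrolysis and decarboxylation, by oligomeric O-acylation through the ring-B phenol, by benzyl transfer to phloroglucinol, or by closure toward the coumarin. The fallback builds the same ring by polyanion acylation instead of a thermal condensation. It sets out from phloroglucinol 9 and acid chloride 6 (made from 4 as in step 4). Houben–Hoesch acylation of 9 with benzyloxyacetonitrile (ZnCl2, HCl, Et2O, 0 °C) would give 2-(benzyloxy)-1-(2,4,6-trihydroxyphenyl)ethan-1-iminium chloride F1, and hydrolysis in hot water would give 2-(benzyloxy)-1-(2,4,6-trihydroxyphenyl)ethan-1-one F2. Treating F2 with LiHMDS (4.5 equiv, THF, −78 °C) and then 6 (1 equiv) should C-acylate the enolate carbon of the polyanion and give 2-(benzyloxy)-1-{3-(benzyloxy)-4-[(tert-butyldimethylsilyl)oxy]phenyl}-3-(2,4,6-trihydroxyphenyl)propane-1,3-dione F3. Cyclodehydration (0.5% H2SO4 in AcOH, 95 °C) would give 3-(benzyloxy)-2-{3-(benzyloxy)-4-[(tert-butyldimethylsilyl)oxy]phenyl}-5,7-dihydroxy-4H-chromen-4-one F4, and TBAF/AcOH would remove the silyl ether. The fallback comes back at 12; if the silyl ether is already lost in the hot acid, 12 is reached directly.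

Step 9. Sulfation may stay incomplete at the hydrogen-bonded 3-OH, run on to the 5-OH, or be accompanied by loss of the O7 silyl group or O4'→O3' silyl migration, giving anionic mixtures that are hard to separate. The fallback installs the sulfates as neutral protected diesters that can be purified on silica. It sets out from 14. 2,2,2-Trichloroethyl chlorosulfate (2.3 equiv, Et3N, DMAP, THF, 0 °C) would give 5-hydroxy-4-oxo-2-{3-{[(2,2,2-trichloroethoxy)sulfonyl]oxy}-4-[(triisopropylsilyl)oxy]phenyl}-7-[(triisopropylsilyl)oxy]-4H-chromen-3-yl 2,2,2-trichloroethyl sulfate F5. Reductive removal of the trichloroethyl groups (Zn dust, HCO2NH4, MeOH, rt) would release the two sulfate monoesters. The fallback comes back at 15.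

Step 1. The dianion may be benzylated with poor O3/O4 selectivity or twice. The fallback replaces dianion control by a protect–benzylate–deprotect sequence that uses the higher acidity of the 4-OH. It sets out from 1. Allyl bromide (1.0 equiv) with K2CO3 (1.0 equiv) in DMF at rt would give ethyl 4-(allyloxy)-3-hydroxybenzoate F6. Benzylation (BnBr, K2CO3, DMF, 60 °C) would give ethyl 4-(allyloxy)-3-(benzyloxy)benzoate F7. Pd(PPh3)4 (cat.) with morpholine in THF would remove the allyl group. The fallback comes back at 2.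

**Further compounds**
F1 | step 6 | 2-(benzyloxy)-1-(2,4,6-trihydroxyphenyl)ethan-1-iminium chloride | [NH2+]=C(COCc1ccccc1)c1c(O)cc(O)cc1O.[Cl-]
F2 | step 6 | 2-(benzyloxy)-1-(2,4,6-trihydroxyphenyl)ethan-1-one | O=C(COCc1ccccc1)c1c(O)cc(O)cc1O
F3 | step 6 | 2-(benzyloxy)-1-{3-(benzyloxy)-4-[(tert-butyldimethylsilyl)oxy]phenyl}-3-(2,4,6-trihydroxyphenyl)propane-1,3-dione (racemic) | O=C(c1ccc(O[Si](C)(C)C(C)(C)C)c(OCc2ccccc2)c1)C(OCc1ccccc1)C(=O)c1c(O)cc(O)cc1O
F4 | step 6 | 3-(benzyloxy)-2-{3-(benzyloxy)-4-[(tert-butyldimethylsilyl)oxy]phenyl}-5,7-dihydroxy-4H-chromen-4-one | O=c1c(OCc2ccccc2)c(-c2ccc(O[Si](C)(C)C(C)(C)C)c(OCc3ccccc3)c2)oc2cc(O)cc(O)c12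
F5 | step 9 | 5-hydroxy-4-oxo-2-{3-{[(2,2,2-trichloroethoxy)sulfonyl]oxy}-4-[(triisopropylsilyl)oxy]phenyl}-7-[(triisopropylsilyl)oxy]-4H-chromen-3-yl 2,2,2-trichloroethyl sulfate | O=c1c(OS(=O)(=O)OCC(Cl)(Cl)Cl)c(-c2ccc(O[Si](C(C)C)(C(C)C)C(C)C)c(OS(=O)(=O)OCC(Cl)(Cl)Cl)c2)oc2cc(O[Si](C(C)C)(C(C)C)C(C)C)cc(O)c12
F6 | step 1 | ethyl 4-(allyloxy)-3-hydroxybenzoate | CCOC(=O)c1ccc(OCC=C)c(O)c1
F7 | step 1 | ethyl 4-(allyloxy)-3-(benzyloxy)benzoate | CCOC(=O)c1ccc(OCC=C)c(OCc2ccccc2)c1
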